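**Assumptions (one line each)**
- The target is achiral; "single enantiomer" is read as the single all‑E geometric isomer (five stereodefined trisubstituted alkenes).
- 2,3,4‑Trimethoxy‑6‑methylbenzaldehyde (CAS 22383‑85‑3) is taken as a catalogue compound; if not, it is one Vilsmeier formylation from 3,4,5‑trimethoxytoluene.

## Retrosynthetic overview
1. No ring is formed: the only ring is a purchased benzene, converted to the hydroxyquinone in the last step by CAN oxidation of a p‑(MOMO)/(MeO) arene.
2. Aryl–CH2 bond: aryl cuprate from bromide 5 plus all‑E hexaprenyl bromide 14 (SN2).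
3. Arene 5: chelation‑controlled demethylation of aldehyde 1 marks the future 3‑OH; then Dakin, bis‑MOM, bromination.
4. Hexaprenyl chain: C15 + C15, farnesyl tolyl sulfone 11 plus 12‑bromofarnesyl acetate 9 (E‑selective SeO2 oxidation), then Pd/LiBHEt3 desulfonylation.

## Route

**Step 1**
Reactants: 1, 2,3,4‑trimethoxy‑6‑methylbenzaldehyde
Product: 2, 2‑hydroxy‑3,4‑dimethoxy‑6‑methylbenzaldehyde
Conditions: BCl3 (1.2 equiv), CH2Cl2, −78 → 0 °C; aq. NaHCO3
Reagents that add atoms: none
Why: Chelation‑directed Lewis‑acid demethylation; boron bound to the formyl oxygen cleaves only the ortho OMe, which differentiates the oxygen that becomes the free OH of the target.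

**Step 2**
Reactants: 2
Product: 3, 3,4‑dimethoxy‑6‑methylbenzene‑1,2‑diol
Conditions: 30% H2O2, NaOH, H2O/THF, 0 °C → rt, Ar; Na2S2O3, then HCl
Reagents that add atoms: hydrogen peroxide, OO
Why: Dakin oxidation of an o‑hydroxybenzaldehyde (aryl migration to O, formate hydrolysis) replaces CHO by OH.

**Step 3**
Reactants: 3
Product: 4, 1,2‑dimethoxy‑3,4‑bis(methoxymethoxy)‑5‑methylbenzene
Conditions: NaH (2.5 equiv), MOMCl (2.5 equiv), DMF/THF, 0 °C → rt
Reagents that add atoms: chloromethyl methyl ether (MOMCl), COCCl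
Why: Williamson‑type acetalisation of both phenols; MOM survives NBS and organolithium/cuprate chemistry and cannot migrate between the two oxygens.

**Step 4**
Reactants: 4
Product: 5, 1‑bromo‑2,3‑dimethoxy‑4,5‑bis(methoxymethoxy)‑6‑methylbenzene
Conditions: NBS (1.05 equiv), MeCN, 0 °C → rt, dark
Reagents that add atoms: N‑bromosuccinimide, O=C1CCC(=O)N1Br
Why: Electrophilic aromatic bromination at the only free position of a very electron‑rich ring.

**Step 5**
Reactants: 6, (2E,6E)‑farnesol
Product: 7, (2E,6E)‑farnesyl acetate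
Conditions: Ac2O, pyridine, DMAP (cat.), CH2Cl2, rt
Reagents that add atoms: acetic anhydride, CC(=O)OC(C)=O
Why: Simple acylation; the acetate protects C1–OH and inductively deactivates the 2,3‑alkene towards the next oxidation.

**Step 6**
Reactants: 7
Product: 8, (2E,6E,10E)‑12‑hydroxy‑3,7,11‑trimethyldodeca‑2,6,10‑trien‑1‑yl acetate
Conditions: SeO2 (0.3 equiv), t‑BuOOH (3 equiv), salicylic acid (0.1 equiv), CH2Cl2, rt; then NaBH4, MeOH, 0 °C
Reagents that add atoms: selenium dioxide, O=[Se]=O (terminal oxidant tert‑butyl hydroperoxide, CC(C)(C)OO)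
Why: Sharpless–Umbreit allylic oxidation (ene then [2,3]‑shift) attacks the most electron‑rich terminal alkene at its E‑methyl, so the 10,11‑alkene becomes stereogenic with E geometry; NaBH4 returns over‑oxidised enal to the alcohol.

**Step 7**
Reactants: 8
Product: 9, (2E,6E,10E)‑12‑bromo‑3,7,11‑trimethyldodeca‑2,6,10‑trien‑1‑yl acetate
Conditions: CBr4, PPh3, CH2Cl2, 0 °C
Reagents that add atoms: carbon tetrabromide, BrC(Br)(Br)Br
Why: Appel bromination of a primary allylic alcohol under neutral conditions; acetate and alkene geometry are untouched.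

**Step 8**
Reactants: 10, (2E,6E)‑farnesyl bromide
Product: 11, (2E,6E)‑farnesyl p‑tolyl sulfone
Conditions: TolSO2Na, DMF, rt
Reagents that add atoms: sodium p‑toluenesulfinate, Cc1ccc(cc1)S(=O)[O-].[Na+]
Why: SN2 S‑alkylation of sulfinate at the primary allylic carbon with retention of the E alkenes.

**Step 9**
Reactants: 11 and 9
Product: 12, (2E,6E,10E,14E,18E)‑3,7,11,15,19,23‑hexamethyl‑13‑(p‑tolylsulfonyl)tetracosa‑2,6,10,14,18,22‑hexaen‑1‑yl acetate (racemic at C13; this centre is removed in step 10)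
Conditions: 11, n‑BuLi (1.0 equiv), THF/DMPU, −78 °C; then 9, −78 → −40 °C
Reagents that add atoms: none
Why: α‑Alkylation of the allyl sulfone anion (Biellmann/Julia‑type coupling) with the allylic bromide forms the C12–C13 bond; the stabilised anion alkylates much faster than it attacks the acetate at −78 °C.

**Step 10**
Reactants: 12
Product: 13, (2E,6E,10E,14E,18E)‑3,7,11,15,19,23‑hexamethyltetracosa‑2,6,10,14,18,22‑hexaen‑1‑ol (all‑E hexaprenol)
Conditions: LiBHEt3 (5 equiv), THF, 0 °C, 30 min; then PdCl2(dppp) (5 mol %), 0 °C → rt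
Reagents that add atoms: none
Why: Super‑Hydride first cleaves the acetate to the alkoxide, which no longer ionises; Pd‑catalysed reductive desulfonylation then delivers hydride to the less substituted π‑allyl terminus, keeping the alkene position and E geometry.

**Step 11**
Reactants: 13
Product: 14, (2E,6E,10E,14E,18E)‑hexaprenyl bromide
Conditions: PBr3 (0.4 equiv), pyridine (cat.), Et2O, −10 → 0 °C; used crude at once
Reagents that add atoms: phosphorus tribromide, BrP(Br)Br
Why: Standard conversion of a primary allylic polyprenol to its bromide without E/Z erosion.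

**Step 12**
Reactants: 5 and 14
Product: 15, 1‑[(2E,6E,10E,14E,18E)‑3,7,11,15,19,23‑hexamethyltetracosa‑2,6,10,14,18,22‑hexaen‑1‑yl]‑2,3‑dimethoxy‑4,5‑bis(methoxymethoxy)‑6‑methylbenzene
Conditions: 5 (2.2 equiv), n‑BuLi (2.2 equiv), THF, −78 °C; CuBr·SMe2 (1.1 equiv), −78 → −40 °C; then 14 (1.0 equiv), −78 → 0 °C
Reagents that add atoms: none
Why: Br/Li exchange then transmetalation gives a diaryl cuprate that displaces the primary allylic bromide in SN2 fashion (the γ‑carbon is disubstituted) with retention of the 2'E alkene.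

**Step 13**
Reactants: 15
Product: 16, 3‑demethylubiquinone‑6 (target)
Conditions: CAN (3 equiv), MeCN/CH2Cl2/H2O, 0 °C, 20 min; then 1 M HCl, THF, rt (hydrolyses any remaining MOM‑oxyquinone)
Reagents that add atoms: water, O
Why: Ce(IV) oxidative dealkylation of the only para‑dialkoxy pair (OMOM/OMe) gives the p‑quinone; the remaining MOM is then a vinylogous acetal‑ester and hydrolyses under mild acid, while the ring OMe stays.

## Compound list
1 | 2,3,4‑trimethoxy‑6‑methylbenzaldehyde | COc1cc(C)c(C=O)c(OC)c1OC | starting material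
2 | 2‑hydroxy‑3,4‑dimethoxy‑6‑methylbenzaldehyde | COc1cc(C)c(C=O)c(O)c1OC | intermediate
3 | 3,4‑dimethoxy‑6‑methylbenzene‑1,2‑diol | COc1cc(C)c(O)c(O)c1OC | intermediate
4 | 1,2‑dimethoxy‑3,4‑bis(methoxymethoxy)‑5‑methylbenzene | COCOc1c(C)cc(OC)c(OC)c1OCOC | intermediate
5 | 1‑bromo‑2,3‑dimethoxy‑4,5‑bis(methoxymethoxy)‑6‑methylbenzene | COCOc1c(C)c(Br)c(OC)c(OC)c1OCOC | intermediate
6 | (2E,6E)‑farnesol | OC/C=C(\C)CC/C=C(\C)CCC=C(C)C | starting material
7 | (2E,6E)‑farnesyl acetate | CC(=O)OC/C=C(\C)CC/C=C(\C)CCC=C(C)C | intermediate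
8 | (2E,6E,10E)‑12‑hydroxyfarnesyl acetate | CC(=O)OC/C=C(\C)CC/C=C(\C)CC/C=C(\C)CO | intermediate
9 | (2E,6E,10E)‑12‑bromofarnesyl acetate | CC(=O)OC/C=C(\C)CC/C=C(\C)CC/C=C(\C)CBr | intermediate
10 | (2E,6E)‑farnesyl bromide | BrC/C=C(\C)CC/C=C(\C)CCC=C(C)C | starting material
11 | (2E,6E)‑farnesyl p‑tolyl sulfone | Cc1ccc(cc1)S(=O)(=O)C/C=C(\C)CC/C=C(\C)CCC=C(C)C | intermediate
12 | C30 13‑tosyl hexaprenyl acetate (racemic at C13) | CC(=O)OC/C=C(\C)CC/C=C(\C)CC/C=C(\C)CC(S(=O)(=O)c1ccc(C)cc1)/C=C(\C)CC/C=C(\C)CCC=C(C)C | intermediate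
13 | all‑E hexaprenol | OC/C=C(\C)CC/C=C(\C)CC/C=C(\C)CC/C=C(\C)CC/C=C(\C)CCC=C(C)C | intermediate
14 | all‑E hexaprenyl bromide | BrC/C=C(\C)CC/C=C(\C)CC/C=C(\C)CC/C=C(\C)CC/C=C(\C)CCC=C(C)C | intermediate
15 | 1‑(all‑E‑hexaprenyl)‑2,3‑dimethoxy‑4,5‑bis(methoxymethoxy)‑6‑methylbenzene | COCOc1c(C)c(C/C=C(\C)CC/C=C(\C)CC/C=C(\C)CC/C=C(\C)CC/C=C(\C)CCC=C(C)C)c(OC)c(OC)c1OCOC | intermediate
16 | 3‑demethylubiquinone‑6: 2‑(all‑E‑hexaprenyl)‑5‑hydroxy‑6‑methoxy‑3‑methyl‑1,4‑benzoquinone | COC1=C(O)C(=O)C(C)=C(C/C=C(\C)CC/C=C(\C)CC/C=C(\C)CC/C=C(\C)CC/C=C(\C)CCC=C(C)C)C1=O | target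

## Summary
- Total steps: 13 (arene branch 1–4; chain branch 5–11, with step 8 as a one‑step side branch; union and endgame 12–13).
- Longest linear sequence: 8 steps (5 → 6 → 7 → 9 → 10 → 11 → 12 → 13, from farnesol).

**Three steps most likely to fail, with fallbacks**
1. Step 6 (SeO2 terminal oxidation: modest yield, internal‑alkene and over‑oxidation by‑products). Fallback: change the disconnection to C10 + C20, coupling (E,E,E)‑geranylgeranyl tolyl sulfone (from commercial geranylgeraniol) with 8‑bromogeranyl acetate, whose SeO2 oxidation is cleaner. Alternatively, build the ω‑E‑allylic alcohol by terminal epoxide formation, cleavage to the aldehyde, E‑selective Wittig with Ph3P=C(Me)CO2Et and DIBAL reduction.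
2. Step 12 (cuprate allylation: SN2′ product, Wurtz dimer, lateral metalation, labile bromide 14). Fallback: switch to Pd‑catalysed Negishi allylation, ArZnCl (from 5) with hexaprenyl acetate or carbonate. Alternatively, convert 14 to hexaprenyl‑SnBu3 and add it to the O‑protected hydroxyquinone with BF3·OEt2 (1,2‑addition then [3,3] shift), followed by re‑oxidation.
3. Step 13 (CAN: o‑quinone by‑products, incomplete MOM loss, polyene damage). Fallback: decouple deprotection from oxidation. Remove both MOM groups under mild acid (no chroman can form, since neither OH is ortho to the prenyl), oxidise the catechol with Ag2O or PhI(OAc)2 to the 4,5‑dimethoxy‑o‑quinone, and hydrolyse its vinylogous ester OMe with dilute acid to the same 2‑hydroxy‑p‑quinone. Alternatively, re‑route the arene via mono‑MOM protection, Baeyer–Villiger and O‑methylation, so the final oxidation is a classical p‑dimethoxy CAN demethylation.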